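A curve gone flat with substrate and partner both still present tempts one to call the catalyst dead, so I left this note for whoever took over the bench.

| setting | eta | gamma | flask |
|---|---|---|---|
| substrate | 0.50 M | 0.50 M | 0.50 M |
| partner | 0.17 M | 0.26 M | 0.350 M |
| free catalyst | 50 mM | 50 mM | 50 mM |
| remark | run made earlier | run made earlier |  |
| time |  |  | 12 h |

- eta (time / h: substrate / %, product / %, catalyst intermediate D / %): 0.833: 91.5, 6.8, 0; 2.00: 89.3, 6.3, 0; 4.00: 85.5, 12.9, 1.3; 10.0: 85.6, 11.4, 1.8
- gamma (time / h: substrate / %, product / %, catalyst intermediate D / %): 2.50: 85.2, 12.0, 1.7; 5.00: 83.8, 13.8, 1.8; 8.00: 82.7, 15.5, 1.1; 10.0: 83.3, 15.7, 1.6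

(readings scatter by 1 percentage point)

1. share of the substrate used up at 12 h
2. product at 12 h, in percent of the substrate charged
3. catalyst intermediate D at 12 h, in percent of the substrate charged

- the earlier runs were read with a standard deviation of 1 percentage point

In the eta run product read flat from about 4.00 h, yet the gamma run, with more partner and the same catalyst charge, read higher at 10.0 h than the eta run did. I therefore treated the plateau as thermodynamic control and reckoned a quotient. With P the product concentration, S the substrate concentration and B the partner charge less P, I took P squared over S times B. The last two gamma readings gave 0.0806, my plateau quotient Q, and the last two eta readings gave 0.0790.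

Taking S as its charge less P, I solved Q for the new flask and got P = 0.0921 M, or 18.4 % product. With catalyst intermediate D read in the gamma run at about 1.35 %, I expected 19.8 % conversion. I asked you to leave the flask alone: the eta run had read flat sooner than the 12 h allowed here.

The forecast gave 20 % conversion, 18.5 % product and 1.5 % catalyst intermediate D, on the ground that “That suggests an equilibrium or a stalled catalyst”.

The flask gave 19.6 %, 17.8 % and 1.72 %.

    partner + free catalyst ⇌ catalyst intermediate A (K = 0.660 /M, k = 1.84 /M/min)
    catalyst intermediate A ⇌ by-product + catalyst intermediate B (K = 0.118 M, k = 3.12 /min)
    catalyst intermediate B ⇌ catalyst intermediate C (K = 2.30, k = 0.119 /min)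
    substrate + catalyst intermediate C ⇌ catalyst intermediate D (K = 2.32 /M, k = 14.0 /M/min)
    catalyst intermediate D ⇌ free catalyst + product (K = 0.252 M, k = 0.565 /min)

The slowest mode of this flask had a half-life of 1.15 h, shorter than the 12 h allowed, and tenfold time made no difference to conversion. The backward turnover of the step from substrate and catalyst intermediate C was 99.7 % of the forward one, so that step ran both ways, and the figures of this flask put Q at 0.0757. For the neighbour flask with 0.88 M of partner, Q gave 29.0 % product. That flask gave 29.2 %.

The readings stem from a simulated flask for substances that don't exist; noise was put on by code.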